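**Plan**

1. Retrosynthesis (cyclohexene numbered C1 = CH–indolyl, C2 = CH, C3 = C–CH3, C4, C5, C6 = quaternary C): cut the aryl–vinyl bond and the C=C of the styryl arm (Suzuki coupling; boron–Wittig on a formyl group at C6), then C3–CH3 (enol triflate coupling), then C1–indolyl (conjugate addition), and last the ring bonds C1–C2 and C4–C5 together.
2. Enabling feature: C6 and C3 lie 1,4 across the ring. With C3 as a ketone carbon and C1 and C5 as formyl carbons, the ring is a mirror-symmetric 4,4-disubstituted cyclohexa-2,5-dienone whose two enantiotopic C=C bonds are exactly C1–C2 and C4–C5. One twofold aldol condensation of a 2,2-disubstituted malonaldehyde with an acetone 1,3-dianion equivalent makes both.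
3. Forward: triol → monosilyl ether → dialdehyde → dienone ([3+3], the only ring formed) → desymmetrizing 1,4-reduction → aryl 1,4-addition with enolate triflation → methylation → desilylation → aldehyde → alkenyl boronate → Suzuki coupling with the bromoindole, which is made once by Pd annulation and serves both indole units.
4. Stereochemistry: C6 by catalyst choice between the enantiotopic enone C=C bonds of the dienone; C1 by aryl addition anti to the CH2OSi group on C6; the E-alkene by syn B–O elimination and stereoretentive coupling.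

Key step: step 3

Remark: the sense of induction in step 4 is not predicted here, so the Phebox ligand antipode that leads to (R)-8 is the one used; 3,3-dimethylpent-4-enal (10) is taken as a catalogue compound.

**Route**

Step 1
Reactants: 1 2-(hydroxymethyl)-2-methylpropane-1,3-diol
Product: 2 2-[[tert-butyl(diphenyl)silyl]oxymethyl]-2-methylpropane-1,3-diol
Conditions: TBDPSCl (1.0 equiv), imidazole (1.2 equiv), DMF, 0 °C to rt; 1 in threefold excess
Reagents that add atoms: tert-butyl(chloro)diphenylsilane CC(C)(C)[Si](Cl)(c1ccccc1)c1ccccc1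
Why: Silyl ether formation on one of three homotopic primary hydroxyl groups (statistical monoprotection), with the cheap triol in excess so that the monoether should dominate; no stereocentre arises because the central carbon keeps two identical CH2OH arms.

Step 2
Reactants: 2 2-[[tert-butyl(diphenyl)silyl]oxymethyl]-2-methylpropane-1,3-diol
Product: 3 2-[[tert-butyl(diphenyl)silyl]oxymethyl]-2-methylpropanedial
Conditions: IBX (3 equiv), EtOAc, 80 °C; filter, concentrate, use at once
Reagents that add atoms: none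
Why: IBX oxidation of both primary alcohols to aldehydes, chosen because the work-up is a filtration and the product, which has no α-hydrogen and so cannot enolize or lose silanol, is spared aqueous base that could deformylate it.

Step 3
Reactants: 3 2-[[tert-butyl(diphenyl)silyl]oxymethyl]-2-methylpropanedial; 4 3-oxopentanedioic acid
Product: 6 4-[[tert-butyl(diphenyl)silyl]oxymethyl]-4-methylcyclohexa-2,5-dien-1-one, via cyclic bis-aldol 5 (not isolated)
Conditions: 4 (1.3 equiv), Et3N (0.2 equiv), THF (0.05 M), 0 °C to rt; then TsOH·H2O (10 mol%), PhMe, 80 °C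
Reagents that add atoms: none
Why: Proposed new method: each carboxyl-activated α-carbon of 4 should add as its enol(ate) to one formyl group of 3 with loss of CO2 (decarboxylative aldol addition), the first addition intermolecular and the second intramolecular, to give the cyclic bis-aldol 5, from which mild acid removes two molecules of water to the cross-conjugated dienone 6, so that ring bonds C2–C3 and C5–C6 of 6 (C1–C2 and C4–C5 of the target ring) arise in one flask. The closest known reaction types are the Robinson–Schöpf and Weiss double condensations of 3-oxopentanedioic acid derivatives with dicarbonyl compounds and the amine-mediated decarboxylative aldol addition of β-keto acids to aldehydes; the twofold Claisen–Schmidt condensation to dibenzylideneacetone shows the same bond pattern in open-chain form. The ring closes in the second aldol addition as a 6-(enolendo)-exo-trig attack on the remaining formyl group, at the sp3 stage, so no trans double bond has to fit into the six-membered ring. No stereocentre survives the step: the carbinol centres of 5 are erased on dehydration and 6 keeps a mirror plane through C1 and C4, which is what lets a catalyst set the quaternary centre in step 4. The step needs ring closure to win over oligomerization and over early dehydration of the first aldol to an E-enone; the quaternary carbon of 3 favours cyclization (geminal disubstitution) and rules out enolization or self-condensation of 3, and decarboxylative activation confines the nucleophile to the two α-carbons of 4 under conditions too mild for dehydration.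

Step 4
Reactants: 6 4-[[tert-butyl(diphenyl)silyl]oxymethyl]-4-methylcyclohexa-2,5-dien-1-one
Product: 8 (4R)-4-[[tert-butyl(diphenyl)silyl]oxymethyl]-4-methylcyclohex-2-en-1-one, via silyl dienol ether 7 (not isolated)
Conditions: Rh(Phebox-iPr)(OAc)2(H2O) (1 mol%; the ligand antipode that gives (R)-8), (EtO)2MeSiH (1.2 equiv), PhMe, 50 °C; then 1 M HCl, THF, 0 °C
Reagents that add atoms: none
Why: Rh–hydride conjugate hydrosilylation of a cross-conjugated dienone (asymmetric 1,4-reduction used as a desymmetrization): the chiral bis(oxazolinyl)phenyl–Rh hydride should reduce only one of the two enantiotopic C=C bonds, which it tells apart through the CH3 versus CH2OTBDPS difference at C4, so that C4 becomes the R stereocentre, and acid hydrolysis of dienol ether 7 returns the enone.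

Step 5
Reactants: 9 4-bromo-2-iodoaniline; 10 3,3-dimethylpent-4-enal
Product: 12 5-bromo-3-(2-methylbut-3-en-2-yl)-1H-indole, via imine 11 (not isolated)
Conditions: Pd(OAc)2 (5 mol%), DABCO (3 equiv), DMF, 85 °C
Reagents that add atoms: none
Why: Pd-catalysed annulation of an ortho-iodoaniline with an aldehyde (condensation to 11, oxidative addition of zerovalent palladium into the carbon–iodine bond, intramolecular Heck-type closure of the enamine tautomer, aromatization), which places the aldehyde's α-substituent at C3 under basic conditions that spare the acid-labile 1,1-dimethylallyl group and leave the slower-reacting C–Br bond for later use.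

Step 6
Reactants: 12 5-bromo-3-(2-methylbut-3-en-2-yl)-1H-indole
Product: 13 5-bromo-3-(2-methylbut-3-en-2-yl)-1-[tri(propan-2-yl)silyl]indole
Conditions: NaH, THF, 0 °C; TIPSCl, rt
Reagents that add atoms: chlorotri(propan-2-yl)silane CC(C)[Si](Cl)(C(C)C)C(C)C
Why: N-silylation of the sodium indolide (protection), needed so that the Grignard reagent of step 7 is not quenched by N–H.

Step 7
Reactants: 13 5-bromo-3-(2-methylbut-3-en-2-yl)-1-[tri(propan-2-yl)silyl]indole; 8 (4R)-4-[[tert-butyl(diphenyl)silyl]oxymethyl]-4-methylcyclohex-2-en-1-one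
Product: 16 [(3S,4R)-4-[[tert-butyl(diphenyl)silyl]oxymethyl]-4-methyl-3-[3-(2-methylbut-3-en-2-yl)-1-[tri(propan-2-yl)silyl]indol-5-yl]cyclohexen-1-yl] trifluoromethanesulfonate, via aryl Grignard reagent 14 (not isolated), via magnesium enolate 15 (not isolated)
Conditions: 13 (1.5 equiv), Mg, LiCl, THF, rt; CuBr·SMe2 (10 mol%), then 8, THF, −40 to −10 °C; then Comins' reagent (1.6 equiv), −40 °C to rt
Reagents that add atoms: N-(5-chloropyridin-2-yl)-1,1,1-trifluoro-N-(trifluoromethylsulfonyl)methanesulfonamide (Comins' reagent) O=S(=O)(N(c1ccc(Cl)cn1)S(=O)(=O)C(F)(F)F)C(F)(F)F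
Why: Cu-catalysed conjugate addition of an aryl Grignard reagent followed by O-triflation of the enolate where it forms: the aryl group should enter C3 axially through the half-chair that holds the bulkier CH2OTBDPS group pseudo-axial, hence anti to it and cis to CH3 (the trans preference of 4-substituted cyclohexenones), which sets C3 as S, and trapping the magnesium enolate fixes the double bond between C1 and C2.

Step 8
Reactants: 16 [(3S,4R)-4-[[tert-butyl(diphenyl)silyl]oxymethyl]-4-methyl-3-[3-(2-methylbut-3-en-2-yl)-1-[tri(propan-2-yl)silyl]indol-5-yl]cyclohexen-1-yl] trifluoromethanesulfonate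
Product: 17 5-[(1S,6R)-6-[[tert-butyl(diphenyl)silyl]oxymethyl]-3,6-dimethylcyclohex-2-en-1-yl]-3-(2-methylbut-3-en-2-yl)-1-[tri(propan-2-yl)silyl]indole
Conditions: MeMgBr (1.5 equiv), Fe(acac)3 (5 mol%), THF/NMP, −30 °C
Reagents that add atoms: methylmagnesium bromide C[Mg]Br
Why: Fe-catalysed cross-coupling of an alkenyl triflate with a methyl Grignard reagent (Kochi–Fürstner coupling), which replaces OTf by CH3 with the C=C position unchanged and should touch neither the silyl groups nor the terminal vinyl group.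

Step 9
Reactants: 17 5-[(1S,6R)-6-[[tert-butyl(diphenyl)silyl]oxymethyl]-3,6-dimethylcyclohex-2-en-1-yl]-3-(2-methylbut-3-en-2-yl)-1-[tri(propan-2-yl)silyl]indole
Product: 18 [(1R,2S)-1,4-dimethyl-2-[3-(2-methylbut-3-en-2-yl)-1H-indol-5-yl]cyclohex-3-en-1-yl]methanol
Conditions: TBAF (3 equiv), THF, rt to 50 °C
Reagents that add atoms: none
Why: Fluoride-induced cleavage of the Si–O and Si–N bonds in one operation (desilylation), freeing the primary alcohol and the indole N–H without affecting either stereocentre.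

Step 10
Reactants: 18 [(1R,2S)-1,4-dimethyl-2-[3-(2-methylbut-3-en-2-yl)-1H-indol-5-yl]cyclohex-3-en-1-yl]methanol
Product: 19 (1R,2S)-1,4-dimethyl-2-[3-(2-methylbut-3-en-2-yl)-1H-indol-5-yl]cyclohex-3-ene-1-carbaldehyde
Conditions: Pr4N[RuO4] (5 mol%), NMO (1.5 equiv), 4 Å MS, CH2Cl2, rt
Reagents that add atoms: none
Why: Ley–Griffith oxidation of the neopentyl-type primary alcohol to the aldehyde, which has no α-hydrogen and cannot epimerize, under neutral conditions that the indole and the alkenes should tolerate.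

Step 11
Reactants: 19 (1R,2S)-1,4-dimethyl-2-[3-(2-methylbut-3-en-2-yl)-1H-indol-5-yl]cyclohex-3-ene-1-carbaldehyde
Product: 20 5-[(1R,6S)-3,6-dimethyl-6-[(E)-2-(4,4,5,5-tetramethyl-1,3,2-dioxaborolan-2-yl)ethenyl]cyclohex-2-en-1-yl]-3-(2-methylbut-3-en-2-yl)-1H-indole
Conditions: CH2(Bpin)2 (2.5 equiv), LiTMP (2.5 equiv, from 2,2,6,6-tetramethylpiperidine and n-BuLi), THF, −78 °C to rt
Reagents that add atoms: 2,2'-methylenebis(4,4,5,5-tetramethyl-1,3,2-dioxaborolane) CC1(C)OB(CB2OC(C)(C)C(C)(C)O2)OC1(C)C
Why: Boron–Wittig olefination, in which the lithiated gem-diboronate adds to the non-enolizable aldehyde and syn elimination of B–O should give the E-alkenyl boronate, the excess base covering the indole N–H.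

Step 12
Reactants: 20 5-[(1R,6S)-3,6-dimethyl-6-[(E)-2-(4,4,5,5-tetramethyl-1,3,2-dioxaborolan-2-yl)ethenyl]cyclohex-2-en-1-yl]-3-(2-methylbut-3-en-2-yl)-1H-indole; 12 5-bromo-3-(2-methylbut-3-en-2-yl)-1H-indole
Product: 21 5-[(1R,6S)-3,6-dimethyl-6-[(E)-2-[3-(2-methylbut-3-en-2-yl)-1H-indol-5-yl]ethenyl]cyclohex-2-en-1-yl]-3-(2-methylbut-3-en-2-yl)-1H-indole
Conditions: Pd(OAc)2 (5 mol%), SPhos (10 mol%), K3PO4 (3 equiv), dioxane/H2O (5:1), 80 °C
Reagents that add atoms: none
Why: Suzuki–Miyaura coupling of the alkenyl boronate with the unprotected bromoindole, which proceeds with retention of the E geometry and forms the last C–C bond without touching C1 or C6.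

**Compound list**

1 | 2-(hydroxymethyl)-2-methylpropane-1,3-diol | CC(CO)(CO)CO | starting material
2 | 2-[[tert-butyl(diphenyl)silyl]oxymethyl]-2-methylpropane-1,3-diol | CC(CO)(CO)CO[Si](c1ccccc1)(c1ccccc1)C(C)(C)C | intermediate
3 | 2-[[tert-butyl(diphenyl)silyl]oxymethyl]-2-methylpropanedial | CC(C=O)(C=O)CO[Si](c1ccccc1)(c1ccccc1)C(C)(C)C | intermediate
4 | 3-oxopentanedioic acid | OC(=O)CC(=O)CC(=O)O | starting material
5 | 4-[[tert-butyl(diphenyl)silyl]oxymethyl]-3,5-dihydroxy-4-methylcyclohexan-1-one (stereoisomer mixture) | CC1(CO[Si](c2ccccc2)(c2ccccc2)C(C)(C)C)C(O)CC(=O)CC1O | intermediate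
6 | 4-[[tert-butyl(diphenyl)silyl]oxymethyl]-4-methylcyclohexa-2,5-dien-1-one | CC1(CO[Si](c2ccccc2)(c2ccccc2)C(C)(C)C)C=CC(=O)C=C1 | intermediate
7 | tert-butyl-[[(1R)-4-[diethoxy(methyl)silyl]oxy-1-methylcyclohexa-2,4-dien-1-yl]methoxy]-diphenylsilane | CCO[Si](C)(OCC)OC1=CC[C@@](C)(CO[Si](c2ccccc2)(c2ccccc2)C(C)(C)C)C=C1 | intermediate
8 | (4R)-4-[[tert-butyl(diphenyl)silyl]oxymethyl]-4-methylcyclohex-2-en-1-one | O=C1C=C[C@](C)(CO[Si](c2ccccc2)(c2ccccc2)C(C)(C)C)CC1 | intermediate
9 | 4-bromo-2-iodoaniline | Nc1ccc(Br)cc1I | starting material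
10 | 3,3-dimethylpent-4-enal | C=CC(C)(C)CC=O | starting material
11 | N-(4-bromo-2-iodophenyl)-3,3-dimethylpent-4-en-1-imine | C=CC(C)(C)CC=Nc1ccc(Br)cc1I | intermediate
12 | 5-bromo-3-(2-methylbut-3-en-2-yl)-1H-indole | C=CC(C)(C)c1c[nH]c2ccc(Br)cc12 | intermediate
13 | 5-bromo-3-(2-methylbut-3-en-2-yl)-1-[tri(propan-2-yl)silyl]indole | C=CC(C)(C)c1cn([Si](C(C)C)(C(C)C)C(C)C)c2ccc(Br)cc12 | intermediate
14 | bromo-[3-(2-methylbut-3-en-2-yl)-1-[tri(propan-2-yl)silyl]indol-5-yl]magnesium | C=CC(C)(C)c1cn([Si](C(C)C)(C(C)C)C(C)C)c2ccc([Mg]Br)cc12 | intermediate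
15 | bromo-[[(3S,4R)-4-[[tert-butyl(diphenyl)silyl]oxymethyl]-4-methyl-3-[3-(2-methylbut-3-en-2-yl)-1-[tri(propan-2-yl)silyl]indol-5-yl]cyclohexen-1-yl]oxy]magnesium | Br[Mg]OC1=C[C@@H](c2ccc3n([Si](C(C)C)(C(C)C)C(C)C)cc(C(C)(C)C=C)c3c2)[C@](C)(CO[Si](c2ccccc2)(c2ccccc2)C(C)(C)C)CC1 | intermediate
16 | [(3S,4R)-4-[[tert-butyl(diphenyl)silyl]oxymethyl]-4-methyl-3-[3-(2-methylbut-3-en-2-yl)-1-[tri(propan-2-yl)silyl]indol-5-yl]cyclohexen-1-yl] trifluoromethanesulfonate | O=S(=O)(OC1=C[C@@H](c2ccc3n([Si](C(C)C)(C(C)C)C(C)C)cc(C(C)(C)C=C)c3c2)[C@](C)(CO[Si](c2ccccc2)(c2ccccc2)C(C)(C)C)CC1)C(F)(F)F | intermediate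
17 | 5-[(1S,6R)-6-[[tert-butyl(diphenyl)silyl]oxymethyl]-3,6-dimethylcyclohex-2-en-1-yl]-3-(2-methylbut-3-en-2-yl)-1-[tri(propan-2-yl)silyl]indole | CC1=C[C@@H](c2ccc3n([Si](C(C)C)(C(C)C)C(C)C)cc(C(C)(C)C=C)c3c2)[C@](C)(CO[Si](c2ccccc2)(c2ccccc2)C(C)(C)C)CC1 | intermediate
18 | [(1R,2S)-1,4-dimethyl-2-[3-(2-methylbut-3-en-2-yl)-1H-indol-5-yl]cyclohex-3-en-1-yl]methanol | CC1=C[C@@H](c2ccc3[nH]cc(C(C)(C)C=C)c3c2)[C@](C)(CO)CC1 | intermediate
19 | (1R,2S)-1,4-dimethyl-2-[3-(2-methylbut-3-en-2-yl)-1H-indol-5-yl]cyclohex-3-ene-1-carbaldehyde | CC1=C[C@@H](c2ccc3[nH]cc(C(C)(C)C=C)c3c2)[C@](C)(C=O)CC1 | intermediate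
20 | 5-[(1R,6S)-3,6-dimethyl-6-[(E)-2-(4,4,5,5-tetramethyl-1,3,2-dioxaborolan-2-yl)ethenyl]cyclohex-2-en-1-yl]-3-(2-methylbut-3-en-2-yl)-1H-indole | CC1=C[C@@H](c2ccc3[nH]cc(C(C)(C)C=C)c3c2)[C@](C)(/C=C/B2OC(C)(C)C(C)(C)O2)CC1 | intermediate
21 | 5-[(1R,6S)-3,6-dimethyl-6-[(E)-2-[3-(2-methylbut-3-en-2-yl)-1H-indol-5-yl]ethenyl]cyclohex-2-en-1-yl]-3-(2-methylbut-3-en-2-yl)-1H-indole | CC1=C[C@@H](c2ccc3[nH]cc(C(C)(C)C=C)c3c2)[C@](C)(/C=C/c2ccc3[nH]cc(C(C)(C)C=C)c3c2)CC1 | target

**Step count and risks**

Total steps: 12. Longest linear sequence: 10 steps (steps 1–4 and 7–12, from triol 1); the indole branch is steps 5 and 6.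

Steps most likely to fail:

1. Step 3 (Proposed new method). What may go wrong: intermolecular aldol addition at both formyl groups (oligomerization), retro-Claisen deformylation of the malonaldehyde, or early dehydration of the first aldol to an E-enone that cannot close. Fallback, from 3 back to 6: the two bonds are made one after the other with known reactions. A Mukaiyama aldol addition of 2-(trimethylsilyloxy)propene to one formyl group of 3 (BF3·OEt2, CH2Cl2, −78 °C) would give 2-[[tert-butyl(diphenyl)silyl]oxymethyl]-3-hydroxy-2-methyl-5-oxohexanal F1. Pyrrolidinium acetate would then close the ring by intramolecular aldol condensation (the ring-forming half of a Robinson annulation) to 4-[[tert-butyl(diphenyl)silyl]oxymethyl]-5-hydroxy-4-methylcyclohex-2-en-1-one F2, and TsOH in toluene at 80 °C would remove the second molecule of water to give 6.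

2. Step 7. What may go wrong: poor facial selectivity of the aryl transfer (CH3 and CH2OTBDPS may differ too little at the ring carbon), competing 1,2-addition to the hindered enone, or enolate equilibration before triflation. Fallback, from 14 and 8 back to 16: a chiral catalyst chooses the face instead of the ring. ZnCl2 would convert 14 into chloro-[3-(2-methylbut-3-en-2-yl)-1-[tri(propan-2-yl)silyl]indol-5-yl]zinc F3. [RhCl(binap)]2 (binap antipode matched to the anti face) with Me3SiCl in THF would add F3 to 8 (Rh-catalysed asymmetric 1,4-addition of an arylzinc reagent) and deliver trimethyl-[[(3S,4R)-4-[[tert-butyl(diphenyl)silyl]oxymethyl]-4-methyl-3-[3-(2-methylbut-3-en-2-yl)-1-[tri(propan-2-yl)silyl]indol-5-yl]cyclohexen-1-yl]oxy]silane F4. MeLi would cleave it to lithium (3S,4R)-4-[[tert-butyl(diphenyl)silyl]oxymethyl]-4-methyl-3-[3-(2-methylbut-3-en-2-yl)-1-[tri(propan-2-yl)silyl]indol-5-yl]cyclohexen-1-olate F5, which Comins' reagent would triflate to 16.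

3. Step 4. What may go wrong: weak discrimination between the enantiotopic C=C bonds with this CH3/CH2OSi pair, or over-reduction to the saturated ketone. Fallback, from 6 back to 8: metal-hydride catalysis is replaced by biocatalysis. An ene-reductase of the Old Yellow Enzyme family with NADPH recycling (glucose, glucose dehydrogenase, buffer with co-solvent, 30 °C) reduces one enantiotopic C=C of 4,4-disubstituted cyclohexadienones by flavin hydride transfer and active-site protonation and would give 8 directly; no new compound is formed.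

**Further compounds**

F1 | step 3 | 2-[[tert-butyl(diphenyl)silyl]oxymethyl]-3-hydroxy-2-methyl-5-oxohexanal (stereoisomer mixture) | CC(=O)CC(O)C(C)(C=O)CO[Si](c1ccccc1)(c1ccccc1)C(C)(C)C
F2 | step 3 | 4-[[tert-butyl(diphenyl)silyl]oxymethyl]-5-hydroxy-4-methylcyclohex-2-en-1-one (stereoisomer mixture) | CC1(CO[Si](c2ccccc2)(c2ccccc2)C(C)(C)C)C=CC(=O)CC1O
F3 | step 7 | chloro-[3-(2-methylbut-3-en-2-yl)-1-[tri(propan-2-yl)silyl]indol-5-yl]zinc | C=CC(C)(C)c1cn([Si](C(C)C)(C(C)C)C(C)C)c2ccc([Zn]Cl)cc12
F4 | step 7 | trimethyl-[[(3S,4R)-4-[[tert-butyl(diphenyl)silyl]oxymethyl]-4-methyl-3-[3-(2-methylbut-3-en-2-yl)-1-[tri(propan-2-yl)silyl]indol-5-yl]cyclohexen-1-yl]oxy]silane | C[Si](C)(C)OC1=C[C@@H](c2ccc3n([Si](C(C)C)(C(C)C)C(C)C)cc(C(C)(C)C=C)c3c2)[C@](C)(CO[Si](c2ccccc2)(c2ccccc2)C(C)(C)C)CC1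
F5 | step 7 | lithium (3S,4R)-4-[[tert-butyl(diphenyl)silyl]oxymethyl]-4-methyl-3-[3-(2-methylbut-3-en-2-yl)-1-[tri(propan-2-yl)silyl]indol-5-yl]cyclohexen-1-olate | [Li]OC1=C[C@@H](c2ccc3n([Si](C(C)C)(C(C)C)C(C)C)cc(C(C)(C)C=C)c3c2)[C@](C)(CO[Si](c2ccccc2)(c2ccccc2)C(C)(C)C)CC1
F0 | step 4 | none | none
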